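**Retrosynthetic overview**

- The route rests on the pattern of the single ring: carbonyl carbon C1 lies between C2–OMe and C6–chain, with C3–H, C5–H and the second carbonyl at C4 para to C1. The quinone is therefore the oxidised form of a 4-methoxyphenol.
- Last disconnection: the C4 carbonyl goes back to C4–OMe and C1=O to C1–OH, giving (R)-1-(2-hydroxy-3,5-dimethoxyphenyl)tridecan-2-yl acetate.
- Key disconnection, the only ring-forming event: bonds C4–C5, C1–C6 and C1–C2. C5, C6 and the whole C1'–C13' chain come from a terminal alkyne, C1 from a CO ligand, and C2(OMe)–C3–C4(OMe) from a 1,3-dimethoxypropenylidene ligand on chromium.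
- Alkyne: tridec-1-ene, epoxidation, hydrolytic kinetic resolution (sets C2'), acetylide opening, acetylation.
- Carbene complex: Cr(CO)6 and LiC≡CSiMe3 with O-methylation, then methanol addition with loss of silicon.

Key step: step 7

Assumption: lithium acetylide–ethylenediamine complex and lithium (trimethylsilyl)acetylide (0.5 M in THF) are bought as such; locants C1–C6 (ring, C1 between C2–OMe and C6–chain) and C1'–C13' (chain, OAc on C2') are used throughout.

**Route**

Step 1
Reactants: 1 tridec-1-ene
Product: 2 rac-2-undecyloxirane
Conditions: mCPBA (1.2 equiv), CH2Cl2, 0 °C to rt; aq. Na2SO3/NaHCO3 wash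
Reagents that add atoms: mCPBA (3-chloroperoxybenzoic acid), OOC(=O)c1cccc(Cl)c1
Why: Prilezhaev epoxidation of an unfunctionalised monosubstituted alkene by a peracid, with no competing group in the substrate.

Step 2
Reactants: 2 rac-2-undecyloxirane
Product: 3 (R)-2-undecyloxirane
Conditions: (R,R)-(salen)Co(OAc) [salen = N,N'-bis(3,5-di-tert-butylsalicylidene)cyclohexane-1,2-diamine dianion; trivalent cobalt, made from the divalent cobalt complex with AcOH and air] (0.5 mol%), H2O (0.55 equiv), THF, 0 °C to rt; chromatography from the diol
Reagents that add atoms: none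
Why: Jacobsen hydrolytic kinetic resolution, in which the (R,R)-catalyst should hydrolyse the (S)-epoxide selectively and leave the (R)-epoxide, so that this step sets the C2' configuration of the target.

Step 3
Reactants: 3 (R)-2-undecyloxirane; 4 lithium acetylide–ethylenediamine complex
Product: 5 (R)-pentadec-1-yn-4-ol
Conditions: 4 (1.5 equiv), DMSO, 0 °C to rt; then H2O
Reagents that add atoms: none
Why: SN2 opening of a terminal epoxide by acetylide at the unsubstituted CH2, so the stereocentre is not involved and stays R.

Step 4
Reactants: 5 (R)-pentadec-1-yn-4-ol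
Product: 6 (R)-pentadec-1-yn-4-yl acetate
Conditions: Ac2O (1.5 equiv), pyridine, DMAP (5 mol%), CH2Cl2, 0 °C to rt
Reagents that add atoms: acetic anhydride, CC(=O)OC(C)=O
Why: DMAP-catalysed O-acylation of a secondary alcohol, which leaves the C–O bond at the stereocentre and the terminal alkyne untouched.

Step 5
Reactants: 7 chromium hexacarbonyl, Cr(CO)6; 8 lithium (trimethylsilyl)acetylide
Product: 10 pentacarbonyl[1-methoxy-3-(trimethylsilyl)prop-2-yn-1-ylidene]chromium, via lithium acylchromate 9 (not isolated)
Conditions: THF, −78 °C to rt; then MeOTf (1.3 equiv), −78 to 0 °C; Ar throughout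
Reagents that add atoms: methyl trifluoromethanesulfonate, COS(=O)(=O)C(F)(F)F
Why: Fischer carbene synthesis, in which the acetylide adds to a CO ligand of zerovalent chromium and the hard methylating agent alkylates the acylate oxygen.

Step 6
Reactants: 10 pentacarbonyl[1-methoxy-3-(trimethylsilyl)prop-2-yn-1-ylidene]chromium
Product: 12 pentacarbonyl[(E)-1,3-dimethoxyprop-2-en-1-ylidene]chromium, via ethynylcarbene complex 11 (not isolated)
Conditions: MeOH (5 equiv), NaOMe (10 mol%), THF, −40 to 0 °C; AcOH quench; rapid chromatography under Ar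
Reagents that add atoms: methanol, CO
Why: Methoxide should cleave the C(sp)–Si bond of this very electron-poor alkynylsilane and methanol then add to the β-carbon of the terminal alkynylcarbene, as in the known base-catalysed conjugate addition of alcohols to alkynyl Fischer carbene complexes and the behaviour of silyl ynones, giving the push-pull alkene as its more stable E isomer, while methoxide exchange at the carbene carbon is degenerate.

Step 7
Reactants: 6 (R)-pentadec-1-yn-4-yl acetate; 12 pentacarbonyl[(E)-1,3-dimethoxyprop-2-en-1-ylidene]chromium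
Product: 14 (R)-1-(2-hydroxy-3,5-dimethoxyphenyl)tridecan-2-yl acetate, via arene chromium tricarbonyl complex 13 (not isolated)
Conditions: 12 (1.5 equiv), degassed THF (0.05 M), 55–60 °C, Ar; then air, Et2O, rt
Reagents that add atoms: none
Why: Thermal loss of one cis CO from the zerovalent chromium carbene 12 opens a site for alkyne 6, which inserts into Cr=C with its unsubstituted carbon bonded to the former carbene carbon (C4–C5); CO insertion then gives a chromium-bound dienylketene (C1–C6), the only ring is closed by 6π-electrocyclisation of that ketene onto the methoxy-bearing β-carbon (C1–C2), and the resulting dienone tautomerises at C2–H to the phenol, held as the η6 chromium tricarbonyl complex until air releases it. The closest known reaction is the Dötz benzannulation of alkenyl(methoxy)carbene chromium complexes with terminal alkynes, applied here to an uncommon β-methoxy-substituted alkenyl ligand. No stereocentre is formed; C2' and its acetate sit two atoms from the alkyne and are untouched by the neutral, aprotic conditions. Two selectivities are needed: the regiochemistry of insertion, secured by the size difference between H and the CH2CH(OAc)C11H23 group of a terminal alkyne, which places the chain next to the CO-derived carbon C1; and CO insertion ahead of a five-membered ring closure, favoured by chromium, by an alkoxy and not an amino carbene, by THF at moderate temperature, and by the β-carbon keeping one hydrogen so that the dienone can aromatise. The E/Z geometry of 12 does not matter because C2 becomes sp3 in the dienone and then aromatic.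

Step 8
Reactants: 14 (R)-1-(2-hydroxy-3,5-dimethoxyphenyl)tridecan-2-yl acetate
Product: 15 (R)-1-(5-methoxy-3,6-dioxocyclohexa-1,4-dien-1-yl)tridecan-2-yl acetate (the target)
Conditions: (NH4)2Ce(NO3)6 (2.5 equiv), MeCN/H2O (2:1), 0 °C, short reaction time
Reagents that add atoms: water, O
Why: Oxidative demethylation of a hydroquinone monomethyl ether, in which two one-electron oxidations give a cation that water captures at C4 and the hemiketal loses methanol to the para-quinone, while the C2 methoxy stays as a vinylogous ester and the acetate survives the brief, cold, mildly acidic medium.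

Crude 14 can be taken into step 8 without chromatography, since any air oxidation of this electron-rich phenol already gives 15.

**Compound list**

1 | tridec-1-ene | C=CCCCCCCCCCCC | starting material
2 | rac-2-undecyloxirane (1,2-epoxytridecane) | CCCCCCCCCCCC1CO1 | intermediate
3 | (R)-2-undecyloxirane | CCCCCCCCCCC[C@@H]1CO1 | intermediate
4 | lithium acetylide–ethylenediamine complex | [Li+].[C-]#C.NCCN | starting material
5 | (R)-pentadec-1-yn-4-ol | CCCCCCCCCCC[C@H](CC#C)O | intermediate
6 | (R)-pentadec-1-yn-4-yl acetate | CCCCCCCCCCC[C@H](CC#C)OC(C)=O | intermediate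
7 | chromium hexacarbonyl, Cr(CO)6 | O=C=[Cr](=C=O)(=C=O)(=C=O)(=C=O)=C=O | starting material
8 | lithium (trimethylsilyl)acetylide | [Li+].[C-]#C[Si](C)(C)C | starting material
9 | lithium pentacarbonyl[1-oxido-3-(trimethylsilyl)prop-2-yn-1-ylidene]chromate (lithium acylchromate) | [Li+].C[Si](C)(C)C#CC([O-])=[Cr](=C=O)(=C=O)(=C=O)(=C=O)=C=O | intermediate
10 | pentacarbonyl[1-methoxy-3-(trimethylsilyl)prop-2-yn-1-ylidene]chromium | C[Si](C)(C)C#CC(OC)=[Cr](=C=O)(=C=O)(=C=O)(=C=O)=C=O | intermediate
11 | pentacarbonyl(1-methoxyprop-2-yn-1-ylidene)chromium (ethynylcarbene complex) | C#CC(OC)=[Cr](=C=O)(=C=O)(=C=O)(=C=O)=C=O | intermediate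
12 | pentacarbonyl[(E)-1,3-dimethoxyprop-2-en-1-ylidene]chromium | CO/C=C/C(OC)=[Cr](=C=O)(=C=O)(=C=O)(=C=O)=C=O | intermediate
13 | tricarbonyl[η6-(R)-1-(2-hydroxy-3,5-dimethoxyphenyl)tridecan-2-yl acetate]chromium (η6 bonding not encoded in the SMILES) | CCCCCCCCCCC[C@H](Cc1cc(OC)cc(OC)c1O)OC(C)=O.O=C=[Cr](=C=O)=C=O | intermediate
14 | (R)-1-(2-hydroxy-3,5-dimethoxyphenyl)tridecan-2-yl acetate | CCCCCCCCCCC[C@H](Cc1cc(OC)cc(OC)c1O)OC(C)=O | intermediate
15 | (R)-1-(5-methoxy-3,6-dioxocyclohexa-1,4-dien-1-yl)tridecan-2-yl acetate | CCCCCCCCCCC[C@H](CC1=CC(=O)C=C(OC)C1=O)OC(C)=O | target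

**Step count**

Total: 8 steps. Longest linear sequence: 6 steps (steps 1, 2, 3, 4, 7, 8); the carbene branch (steps 5, 6) joins at step 7.

**Steps most likely to fail**

1. Step 7. The β-methoxy donor may hold the CO ligands too firmly for CO loss at a temperature the complex survives, or ring closure may run without CO insertion to five-membered products. The fallback builds the arene from a phenol and sets out from epoxide 3, returning at 15. Guaiacol is protected (NaH, MOMCl, THF) as 1-methoxy-2-(methoxymethoxy)benzene F1. Directed ortho-lithiation (n-BuLi, THF, 0 °C) next to the acetal oxygen gives [3-methoxy-2-(methoxymethoxy)phenyl]lithium F2. This opens 3 at the terminal carbon (BF3·OEt2, −78 °C) to (R)-1-[3-methoxy-2-(methoxymethoxy)phenyl]tridecan-2-ol F3. Acetylation as in step 4 gives (R)-1-[3-methoxy-2-(methoxymethoxy)phenyl]tridecan-2-yl acetate F4. Aqueous HCl in THF removes the acetal to give (R)-1-(2-hydroxy-3-methoxyphenyl)tridecan-2-yl acetate F5. Teuber oxidation with (KSO3)2NO (KH2PO4 buffer, acetone/water) at the free para position gives 15.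

2. Step 6. Desilylation and conjugate addition may fall out of step, with oligomerisation of the transient terminal alkynylcarbene or a second methanol addition to the β,β-dimethoxy acetal. The fallback brings the C=C–O unit in preformed; it sets out from 7 and returns at 12. Purchased (Z)-1-bromo-2-ethoxyethene is exchanged with t-BuLi (2 equiv, THF, −78 °C) to (Z)-2-ethoxyvinyllithium F6. This adds to Cr(CO)6 to give lithium pentacarbonyl[(Z)-3-ethoxy-1-oxidoprop-2-en-1-ylidene]chromate F7. MeOTf gives pentacarbonyl[(Z)-3-ethoxy-1-methoxyprop-2-en-1-ylidene]chromium F8. NaOMe (10 mol%) in MeOH then exchanges the β-ethoxy group for methoxy by addition–elimination at C3, the path by which amines displace β-alkoxy groups in such complexes, with equilibration to the E isomer 12.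

3. Step 8. Oxidation may take the ortho course (loss of the C2 methyl to an ortho-quinone) or go on to degrade the electron-rich ring. The fallback separates oxidation from hydrolysis; it sets out from 14 and returns at 15. PhI(OAc)2 in MeOH at 0 °C should trap the oxidised phenol at C4 as the quinone monoketal (R)-1-(3,3,5-trimethoxy-6-oxocyclohexa-1,4-dien-1-yl)tridecan-2-yl acetate F9. Wet silica gel with oxalic acid in CH2Cl2 then hydrolyses the ketal to 15.

**Further compounds**

F1 | step 7 | 1-methoxy-2-(methoxymethoxy)benzene | COCOc1ccccc1OC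
F2 | step 7 | [3-methoxy-2-(methoxymethoxy)phenyl]lithium | [Li]c1cccc(OC)c1OCOC
F3 | step 7 | (R)-1-[3-methoxy-2-(methoxymethoxy)phenyl]tridecan-2-ol | CCCCCCCCCCC[C@H](Cc1cccc(OC)c1OCOC)O
F4 | step 7 | (R)-1-[3-methoxy-2-(methoxymethoxy)phenyl]tridecan-2-yl acetate | CCCCCCCCCCC[C@H](Cc1cccc(OC)c1OCOC)OC(C)=O
F5 | step 7 | (R)-1-(2-hydroxy-3-methoxyphenyl)tridecan-2-yl acetate | CCCCCCCCCCC[C@H](Cc1cccc(OC)c1O)OC(C)=O
F6 | step 6 | (Z)-2-ethoxyvinyllithium | CCO/C=C\[Li]
F7 | step 6 | lithium pentacarbonyl[(Z)-3-ethoxy-1-oxidoprop-2-en-1-ylidene]chromate | [Li+].CCO/C=C\C([O-])=[Cr](=C=O)(=C=O)(=C=O)(=C=O)=C=O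
F8 | step 6 | pentacarbonyl[(Z)-3-ethoxy-1-methoxyprop-2-en-1-ylidene]chromium | CCO/C=C\C(OC)=[Cr](=C=O)(=C=O)(=C=O)(=C=O)=C=O
F9 | step 8 | (R)-1-(3,3,5-trimethoxy-6-oxocyclohexa-1,4-dien-1-yl)tridecan-2-yl acetate | CCCCCCCCCCC[C@H](CC1=CC(OC)(OC)C=C(OC)C1=O)OC(C)=O
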